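The ten-membered carbocycle (ring carbons numbered from the isopropenyl-bearing C1 to the senecioate-bearing C10) is closed last at the bond between C4, the methyl-bearing tertiary carbinol, and C5, the angelate-bearing carbon. The key step exploits this vicinal C4/C5 dioxygenation: in the open-chain precursor both carbons are carbonyls, a C4 methyl ketone next to a C3 p-methoxybenzyl ether and a C5 aldehyde one methylene from the cis C7–C8 epoxide, and SmI2 joins these two like-polarity carbons reductively (pinacol coupling), forming the ring and both carbinol stereocentres in one operation. The chain, already carrying the C9 acetate and C10 senecioate, comes from (R)-carvone and a (Z)-vinyl iodide.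

Key step: step 15

Remark: the numbering above (C2 and C6 methylenes, C3 free carbinol, C8 methyl-bearing epoxide carbon, C9 acetate carbon) is kept for all intermediates; PMB = 4-methoxybenzyl, TBS = tert-butyldimethylsilyl; (R)-carvone and 3-(TBS-oxy)propanal are taken as commercial.

Step 1
Reactants: 1 (R)-(−)-carvone
Product: 2 (−)-cis-carveol [(1R,5R)-2-methyl-5-(prop-1-en-2-yl)cyclohex-2-en-1-ol]
Conditions: NaBH4, CeCl3·7H2O, MeOH, −78 °C
Reagents that add atoms: none
Why: Luche 1,2-reduction, in which axial hydride delivery should give the equatorial alcohol cis to the isopropenyl group, so that the carvone stereocentre (C1) sets C3.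

Step 2
Reactants: 2 (−)-cis-carveol
Product: 3 cis-carveol epoxide (hydroxyl, oxirane oxygen and isopropenyl all on one ring face)
Conditions: VO(acac)2 (cat.), t-BuOOH, CH2Cl2, 0 °C → rt
Reagents that add atoms: tert-butyl hydroperoxide, CC(C)(C)OO
Why: Hydroxyl-directed vanadium-catalysed epoxidation should engage only the allylic-alcohol double bond (isopropenyl untouched) and deliver oxygen syn to the hydroxyl; the two new centres are temporary.

Step 3
Reactants: 3 cis-carveol epoxide
Product: 4 PMB ether of 3
Conditions: NaH, PMBCl, Bu4NI (cat.), THF/DMF, 0 °C → rt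
Reagents that add atoms: 4-methoxybenzyl chloride, COc1ccc(CCl)cc1
Why: Williamson etherification; Payne rearrangement is excluded because the alkoxide sits on the same face as the oxirane oxygen and cannot attack it from behind.

Step 4
Reactants: 4 PMB ether of 3
Product: 6 tertiary allylic alcohol (6-PMB-oxy-1-methyl-4-isopropenylcyclohex-2-en-1-ol; hydroxyl, PMB ether and isopropenyl all cis), via hydroxy selenide 5 (not isolated)
Conditions: (PhSe)2, NaBH4, EtOH, 80 °C; then 30% H2O2, pyridine, THF, 0 °C → rt
Reagents that add atoms: none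
Why: Selenolate opening of the epoxide at the secondary carbon (future C9) in the trans-diaxial (Fürst–Plattner) sense, followed by selenoxide syn-elimination, which can only run toward future C10, should give the transposed tertiary allylic alcohol.

Step 5
Reactants: 6 tertiary allylic alcohol
Product: 7 (1R,4R,6R)-4-[(4-methoxyphenyl)methoxy]-3-methyl-6-(prop-1-en-2-yl)cyclohex-2-en-1-ol (all-cis)
Conditions: Ph3SiOReO3 (2 mol %), Et2O, −50 → 0 °C
Reagents that add atoms: none
Why: Oxo-rhenium-catalysed 1,3-transposition of an allylic alcohol ([3,3] shift of the perrhenate ester), driven by formation of the trisubstituted alkene; being suprafacial it should place the new C10 hydroxyl on the face the tertiary hydroxyl occupied, cis to isopropenyl.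

Step 6
Reactants: 7 all-cis secondary allylic alcohol
Product: 8 epoxy alcohol (ring epoxide syn to the C10 hydroxyl)
Conditions: VO(acac)2 (cat.), t-BuOOH, CH2Cl2, 0 °C → rt
Reagents that add atoms: tert-butyl hydroperoxide, CC(C)(C)OO
Why: Hydroxyl-directed vanadium-catalysed epoxidation marks the ring alkene for cleavage while sparing the isopropenyl group; the epoxide centres are destroyed in step 8, so its facial course is irrelevant.

Step 7
Reactants: 8 epoxy alcohol
Product: 9 epoxy senecioate (3-methylbut-2-enoate of 8)
Conditions: 3-methylbut-2-enoic acid, DCC, DMAP (cat.), CH2Cl2, 0 °C → rt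
Reagents that add atoms: 3-methylbut-2-enoic acid (senecioic acid), CC(C)=CC(=O)O
Why: Steglich esterification installs the C10 ester while C10 is the only free hydroxyl; the carbodiimide route avoids the deconjugation seen with the acid chloride and amine bases.

Step 8
Reactants: 9 epoxy senecioate
Product: 10 keto aldehyde (2S,3R,5R)-5-[(4-methoxyphenyl)methoxy]-1,6-dioxo-3-(prop-1-en-2-yl)heptan-2-yl 3-methylbut-2-enoate
Conditions: H5IO6, THF/H2O, 0 °C → rt; used crude
Reagents that add atoms: water, O
Why: Periodic acid hydrolyses the trisubstituted epoxide and cleaves the resulting glycol (Malaprade-type cleavage) to the C4 methyl ketone and C9 aldehyde; unlike ozone it leaves the isopropenyl and senecioate alkenes alone.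

Step 9
Reactants: 11 3-[(tert-butyldimethylsilyl)oxy]propanal
Product: 12 (Z)-tert-butyl[(4-iodopent-3-en-1-yl)oxy]dimethylsilane
Conditions: EtPPh3I, n-BuLi, THF, 0 °C; I2, −78 °C; NaN(SiMe3)2, −20 °C; then 11, −78 °C → rt
Reagents that add atoms: ethyltriphenylphosphonium iodide, CC[P+](c1ccccc1)(c1ccccc1)c1ccccc1.[I-]; iodine, II
Why: Wittig olefination with the non-stabilised α-iodo ylide (Stork–Zhao-type iodo-olefination) should give, under kinetic control, the (Z)-iodoalkene with iodine cis to the chain.

Step 10
Reactants: 10 keto aldehyde; 12 (Z)-vinyl iodide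
Product: 13 (Z)-allylic alcohol (C8–C9 bond formed; 9,10-anti)
Conditions: CrCl2 (5 equiv), NiCl2 (2 mol %), DMSO, rt
Reagents that add atoms: none
Why: Nozaki–Hiyama–Kishi coupling, in which the alkenylchromium adds only to the aldehyde (ketone and esters spared) with retention of alkene geometry; polar Felkin–Anh attack anti to the C10 acyloxy group should set C9.

Step 11
Reactants: 13 (Z)-allylic alcohol
Product: 14 erythro epoxy alcohol (C7–C8 cis-epoxide)
Conditions: Ti(OiPr)4 (1.1 equiv), L-(+)-diisopropyl tartrate (1.3 equiv), t-BuOOH, 4 Å sieves, CH2Cl2, −20 °C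
Reagents that add atoms: tert-butyl hydroperoxide, CC(C)(C)OO
Why: Sharpless asymmetric epoxidation in the matched sense, where the L-tartrate face preference coincides with the erythro preference imposed by 1,2-allylic strain from the C8 methyl, should set C7 and C8; the metal-bound alkoxide confines oxidation to this alkene.

Step 12
Reactants: 14 erythro epoxy alcohol
Product: 15 epoxy acetate
Conditions: Ac2O, pyridine, DMAP (cat.), CH2Cl2, 0 °C
Reagents that add atoms: acetic anhydride, CC(=O)OC(C)=O
Why: Standard acylation of the only free hydroxyl (C9), done promptly to forestall senecioate migration from C10.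

Step 13
Reactants: 15 epoxy acetate
Product: 16 primary alcohol (C5 hydroxyl)
Conditions: Bu4NF/AcOH (1:1), THF, 0 °C → rt
Reagents that add atoms: none
Why: Buffered fluoride desilylation removes the primary TBS ether without touching the esters or triggering acid-promoted attack of the new hydroxyl on the epoxide.

Step 14
Reactants: 16 primary alcohol
Product: 17 keto aldehyde (C5 aldehyde, C4 methyl ketone; cyclisation precursor)
Conditions: Dess–Martin periodinane, NaHCO3, CH2Cl2, 0 °C; used at once
Reagents that add atoms: none
Why: Dess–Martin oxidation under buffered, amine-free conditions should give the β,γ-epoxy aldehyde without β-elimination of the oxirane.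

Step 15
Reactants: 17 keto aldehyde
Product: 18 ten-membered diol (C4 tertiary and C5 secondary hydroxyls trans; C3 PMB ether)
Conditions: SmI2 (3 equiv), THF, 2 mM, slow addition of 17, −78 → −20 °C; sat. NH4Cl
Reagents that add atoms: none
Why: Single-electron transfer from SmI2 to the C5 aldehyde gives a samarium-bound ketyl radical that adds to the C4 ketone, and a second electron delivers the samarium diolate (intramolecular ketone–aldehyde pinacol coupling, the known SmI2 and McMurry-type pinacol cyclisation extended to a ten-membered carbocycle). The ring closes by a 10-exo-trig addition of the ketyl to the ketone carbonyl, helped by the turn that the cis C7–C8 epoxide imposes on the chain and by high dilution. C4 is controlled by chelation: trivalent samarium bridges the ketone oxygen and the C3 PMB ether, so C5 should add anti to C2 and place the C4 hydroxyl syn to the C3 oxygen (Cram-chelate sense). C5 is controlled by the samarium-bridged diolate geometry with an antiperiplanar C3–C4–C5–C6 backbone, which should give the trans diol as in pinacol closures of rings of ten or more members; this is the less secure centre. The step needs chemoselective reduction of the aldehyde beside the acetate, the senecioate, the epoxide and the α-alkoxy ketone, which additive-free SmI2 at low temperature should secure because aldehydes are reduced first.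

Step 16
Reactants: 18 ten-membered diol
Product: 19 C5 angelate (C3 PMB ether)
Conditions: angelic acid, 2,4,6-trichlorobenzoyl chloride, Et3N, toluene, rt; then 18, toluene, 80 °C (no DMAP)
Reagents that add atoms: angelic acid, C/C=C(/C)C(=O)O
Why: Yamaguchi-type mixed-anhydride esterification acylates the secondary C5 hydroxyl in preference to the tertiary C4 hydroxyl, and the DMAP-free protocol avoids isomerisation of the angelate to the tiglate.

Step 17
Reactants: 19 C5 angelate
Product: 20 target CNP0298989.1
Conditions: DDQ, CH2Cl2/pH 7 buffer (10:1), 0 °C → rt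
Reagents that add atoms: none
Why: Oxidative cleavage of the PMB ether with DDQ is neutral and spares the three esters, the epoxide and the alkenes; the aqueous phase hydrolyses any p-methoxybenzylidene acetal formed with the neighbouring C4 hydroxyl.

Compound list
1 | (R)-(−)-carvone | C=C(C)[C@@H]1CC=C(C)C(=O)C1 | starting material
2 | (−)-cis-carveol, (1R,5R) | C=C(C)[C@H]1C[C@@H](O)C(C)=CC1 | intermediate
3 | cis-carveol epoxide (OH, oxirane O and isopropenyl cis) | C=C(C)[C@H]1C[C@@H](O)[C@@]2(C)O[C@H]2C1 | intermediate
4 | PMB ether of 3 | C=C(C)[C@H]1C[C@@H](OCc2ccc(OC)cc2)[C@@]3(C)O[C@H]3C1 | intermediate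
5 | hydroxy selenide (phenylseleno group trans to the tertiary hydroxyl) | C=C(C)[C@H]1C[C@@H](OCc2ccc(OC)cc2)[C@@](C)(O)[C@H]([Se]c2ccccc2)C1 | intermediate
6 | tertiary allylic alcohol, all-cis | C=C(C)[C@H]1C[C@@H](OCc2ccc(OC)cc2)[C@@](C)(O)C=C1 | intermediate
7 | (1R,4R,6R)-4-[(4-methoxyphenyl)methoxy]-3-methyl-6-(prop-1-en-2-yl)cyclohex-2-en-1-ol | C=C(C)[C@H]1C[C@@H](OCc2ccc(OC)cc2)C(C)=C[C@H]1O | intermediate
8 | epoxy alcohol (epoxide syn to C10 hydroxyl) | C=C(C)[C@H]1C[C@@H](OCc2ccc(OC)cc2)[C@@]3(C)O[C@H]3[C@H]1O | intermediate
9 | epoxy senecioate | C=C(C)[C@H]1C[C@@H](OCc2ccc(OC)cc2)[C@@]3(C)O[C@H]3[C@H]1OC(=O)C=C(C)C | intermediate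
10 | keto aldehyde, (2S,3R,5R)-5-[(4-methoxyphenyl)methoxy]-1,6-dioxo-3-(prop-1-en-2-yl)heptan-2-yl 3-methylbut-2-enoate | O=C[C@@H](OC(=O)C=C(C)C)[C@@H](C(C)=C)C[C@@H](OCc1ccc(OC)cc1)C(C)=O | intermediate
11 | 3-[(tert-butyldimethylsilyl)oxy]propanal | O=CCCO[Si](C)(C)C(C)(C)C | starting material
12 | (Z)-tert-butyl[(4-iodopent-3-en-1-yl)oxy]dimethylsilane | I/C(C)=C\CCO[Si](C)(C)C(C)(C)C | intermediate
13 | (Z)-allylic alcohol, C9 hydroxyl anti to C10 senecioate | CC(C)(C)[Si](C)(C)OCC/C=C(C)\[C@@H](O)[C@@H](OC(=O)C=C(C)C)[C@@H](C(C)=C)C[C@@H](OCc1ccc(OC)cc1)C(C)=O | intermediate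
14 | erythro epoxy alcohol (C7–C8 cis-epoxide, configuration of the target) | CC(C)(C)[Si](C)(C)OCC[C@H]1O[C@@]1(C)[C@@H](O)[C@@H](OC(=O)C=C(C)C)[C@@H](C(C)=C)C[C@@H](OCc2ccc(OC)cc2)C(C)=O | intermediate
15 | epoxy acetate (C9 acetate, C10 senecioate, C5 TBS ether) | CC(C)(C)[Si](C)(C)OCC[C@H]1O[C@@]1(C)[C@@H](OC(C)=O)[C@@H](OC(=O)C=C(C)C)[C@@H](C(C)=C)C[C@@H](OCc2ccc(OC)cc2)C(C)=O | intermediate
16 | primary alcohol (C5 hydroxyl) | OCC[C@H]1O[C@@]1(C)[C@@H](OC(C)=O)[C@@H](OC(=O)C=C(C)C)[C@@H](C(C)=C)C[C@@H](OCc2ccc(OC)cc2)C(C)=O | intermediate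
17 | keto aldehyde (C5 aldehyde, C4 methyl ketone, C3 PMB ether) | O=CC[C@H]1O[C@@]1(C)[C@@H](OC(C)=O)[C@@H](OC(=O)C=C(C)C)[C@@H](C(C)=C)C[C@@H](OCc2ccc(OC)cc2)C(C)=O | intermediate
18 | ten-membered diol (C4 and C5 hydroxyls trans, other centres as in the target, C3 PMB ether) | C=C(C)[C@H]1C[C@@H](OCc2ccc(OC)cc2)[C@](C)(O)[C@@H](O)C[C@H]3O[C@@]3(C)[C@@H](OC(C)=O)[C@H]1OC(=O)C=C(C)C | intermediate
19 | C5 angelate, C3 PMB ether | C=C(C)[C@H]1C[C@@H](OCc2ccc(OC)cc2)[C@](C)(O)[C@@H](OC(=O)/C(C)=C\C)C[C@H]3O[C@@]3(C)[C@@H](OC(C)=O)[C@H]1OC(=O)C=C(C)C | intermediate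
20 | CNP0298989.1 (1R,3R,4S,5S,7R,8R,9S,10S in the numbering used here) | C=C(C)[C@H]1C[C@@H](O)[C@](C)(O)[C@@H](OC(=O)/C(C)=C\C)C[C@H]2O[C@@]2(C)[C@@H](OC(C)=O)[C@H]1OC(=O)C=C(C)C | target

Total step count: 17. Longest linear sequence: 16 (steps 1–8 and 10–17 from (R)-carvone).

Steps most likely to fail

Step 15. The ketyl may be reduced further or couple between molecules before the ten-membered ring closes. Even when it closes, the ketyl carbon may add through the alternative samarium-bridged geometry with a gauche backbone, so that facial selectivity at C5 is poor or reversed. The fallback sets out from 17 and accepts that outcome: the same reductive closure then gives the C5-epimeric cis diol F1. Its secondary carbinol is esterified with inversion under Mitsunobu conditions (PPh3, diisopropyl azodicarboxylate, angelic acid, toluene, 0 °C); vicinal diols are known to esterify at the secondary centre with inversion through a dioxaphosphorane. C5 is thus set by SN2 displacement instead of by the C–C bond formation, and the route is rejoined at 19.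

Step 11. The cis substituent on the alkene slows oxygen transfer from the titanium tartrate complex, so erythro selectivity may erode and the long exposure to Ti(OiPr)4 may allow senecioate migration to C9. The fallback sets out from 10 and 12 and sets C9 by ketone reduction instead of by the epoxidation. The Nozaki–Hiyama–Kishi coupling is run under catalyst control (CrCl2, a chiral oxazoline–sulfonamide ligand, NiCl2·(2,9-dimethyl-1,10-phenanthroline), Mn, Cp2ZrCl2, LiCl) to give the C9-epimeric allylic alcohol F2. Its hydroxyl-directed epoxidation under 1,3-allylic-strain control (t-BuOOH, Ti(OiPr)4 without tartrate, −20 °C) should give the threo epoxy alcohol F3, which already has the required oxirane configuration. Dess–Martin oxidation gives the epoxy ketone F4, and chelation-controlled reduction with Zn(BH4)2 (Et2O, −20 °C) should give the erythro epoxy alcohol, rejoining the route at 14.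

Step 5. The perrhenate ester may ionise instead of rearranging, which would lead to elimination toward dienes (and aromatisation) and to loss of the suprafacial transfer, that is, epimerisation at C10. The fallback sets out from 6 and replaces the isomerisation by an oxidation–reduction pair. Oxidative 1,3-transposition with pyridinium chlorochromate, [C5H5NH][CrO3Cl] (CH2Cl2, rt; Babler–Dauben oxidation), gives the enone F5. 1,2-Reduction with LiBH(s-Bu)3 (THF, −78 °C) from the face opposite the adjacent isopropenyl group should then give the cis alcohol, rejoining the route at 7.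

Further compounds
F1 | step 15 | C5-epimeric ten-membered diol (C4 and C5 hydroxyls cis, C3 PMB ether) | C=C(C)[C@H]1C[C@@H](OCc2ccc(OC)cc2)[C@](C)(O)[C@H](O)C[C@H]3O[C@@]3(C)[C@@H](OC(C)=O)[C@H]1OC(=O)C=C(C)C
F2 | step 11 | C9-epimeric (Z)-allylic alcohol (C9 hydroxyl syn to C10 senecioate) | CC(C)(C)[Si](C)(C)OCC/C=C(C)\[C@H](O)[C@@H](OC(=O)C=C(C)C)[C@@H](C(C)=C)C[C@@H](OCc1ccc(OC)cc1)C(C)=O
F3 | step 11 | threo epoxy alcohol (oxirane as in the target, C9 epimeric) | CC(C)(C)[Si](C)(C)OCC[C@H]1O[C@@]1(C)[C@H](O)[C@@H](OC(=O)C=C(C)C)[C@@H](C(C)=C)C[C@@H](OCc2ccc(OC)cc2)C(C)=O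
F4 | step 11 | epoxy ketone (C9 carbonyl) | CC(C)(C)[Si](C)(C)OCC[C@H]1O[C@@]1(C)C(=O)[C@@H](OC(=O)C=C(C)C)[C@@H](C(C)=C)C[C@@H](OCc2ccc(OC)cc2)C(C)=O
F5 | step 5 | enone, 4-[(4-methoxyphenyl)methoxy]-3-methyl-6-(prop-1-en-2-yl)cyclohex-2-en-1-one (ether and isopropenyl cis) | C=C(C)[C@H]1C[C@@H](OCc2ccc(OC)cc2)C(C)=CC1=O
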